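Product above 95.0% of the starting material was impossible in this flask, since each product takes one coupling partner, the limiting reagent of the charge; the question was how far below that it stopped.

    coupling partner + free catalyst → catalyst intermediate A (k1 = 0.513 M⁻¹ s⁻¹)
    catalyst intermediate A ⇌ by-product + catalyst intermediate B (K2 = 0.23 M, k2 = 0.708 s⁻¹)
    starting material + catalyst intermediate B → catalyst intermediate C (k3 = 7.41 M⁻¹ s⁻¹)
    catalyst intermediate C → free catalyst + product (k4 = 0.224 s⁻¹)
    catalyst intermediate C → spent catalyst (k5 = 0.00916 s⁻¹)
    coupling partner → decomposed reagent (k6 = 0.00539 s⁻¹)
    coupling partner + protic impurity → quenched reagent (k7 = 0.0250 M⁻¹ s⁻¹)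

starting material 1.9 M; coupling partner 0.950 equiv; protic impurity 0.380 M; free catalyst 2 mol%; time 8.0 h

- which holds at 8.0 h: what has brought the reaction to rest, or that it has not come to rest (it is still moving / all of the starting material has reacted / forward and back rates have come level / no working catalyst is left / the coupling partner has run out first)
- conversion of starting material at 8.0 h
- amount of product at 8.0 h, in percent of the starting material charged

My reckoning counted the coupling partner's life in catalyst turns.

1. First instants. The flask's free catalyst met c(coupling partner) = 1.80 M. With concentrations held at their charge, capture by free catalyst had a half-life of 0.59 min, the quench 1.2 min and decomposition 2.1 min, so capture was the shortest. But captured catalyst is no longer free. One turn meant a wait W = 1.08 s as free catalyst, then a longer round time τ = 5.77 s through the intermediates. Of that time, catalyst intermediate C, the resting state, took 4.29 s.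

2. Middle. I dropped the back step and let decomposition and quench alone run the partner down, impurity held at its charge, with lifetime L = 67.2 s. Integrating the turn rate over that decay gave the turn budget, the turns each catalyst can make before the partner has decayed: T = (L/τ)·ln(1 + τ/W) = 21.5.

3. End. At catalyst intermediate C, product competes with spent catalyst, so a catalyst survives S = 24.5 turns on average. The budget was smaller, and exp(−T/S) put the catalyst still alive at an estimated 41.6%. I therefore expected the partner to go first, with product S·(loading)·(1 − exp(−T/S)) = 28.6%.

The forecast said the coupling partner has run out first, with conversion 34% (28% to 41%) and product 32.5% (26% to 39%), higher than my product. Its grounds: “The partner is therefore gone within minutes”.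

The simulated flask ended thus: the coupling partner has run out first, with 0% of its coupling partner left at 8.00 h. Its conversion was 33.7% and its product 32.4%, against 28.6% from my budget of 21.5 turns, and 33.8% of its catalyst was free at 8.00 h. The neighbour flask with 1.5 M of protic impurity had L = 23.3 s, so its budget shrank to 7.46 turns and my reckoning gave 12.9% product. That neighbour flask held 17.8% of product, with 63.6% of its catalyst free.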